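**Plan**

- Retrosynthesis: the quinone is traced back to a dibenzyl hydroquinone (ring B, carried intact). Ring A and the pyran are then opened together by cutting C8a–C4a, C5–C6 and C6–C7. This leaves a chromium alkoxy(1,2-dimethoxyvinyl)carbene whose alkoxy group is an (S)-2-arylpent-4-yn-1-ol. That alcohol is cut at C3–C4 (enolate propargylation) and at C3–C1' (malonate arylation).
- Enabling feature: ring A is a hydroquinone monoether. The ring oxygen O1 sits on C8a, para to the only free hydroxyl on C6, with the C7 and C8 methoxy groups between them. A Dötz benzannulation writes exactly this pattern: C8a is the alkoxycarbene carbon, C6 an inserted CO, C7/C8 the vinyl carbons and C4a/C5 the alkyne.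
- Forward order: ring B is built first from 2,3-dimethoxyphenol and taken via its bromide to an arylacetic acid. The C2–C3–C4–alkyne chain is attached next. Pyran and ring A then form in one operation, and debenzylation/oxidation of ring B to the quinone comes last.
- Stereochemistry: C3, the only stereocentre, is set by Evans alkylation of the arylacetyl imide of (S)-4-benzyloxazolidin-2-one with propargyl bromide and is not touched afterwards.

Key step: step 13

Assumption: the enol ether 18 is carried as its Z isomer; any E isomer present would be lithiated at the same carbon and should converge on the same arene, because C7 and C8 end up as aromatic carbons.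

**Route**

Step 1
Reactants: 1 2,3-dimethoxyphenol
Product: 2 2,3-dimethoxy-1,4-benzoquinone
Conditions: Fremy's salt (2.2 equiv), KH2PO4, H2O/acetone, 0 °C to rt
Reagents that add atoms: Fremy's salt (dipotassium nitrosodisulfonate), [K+].[K+].[O]N(S(=O)(=O)[O-])S(=O)(=O)[O-]
Why: Teuber oxidation, in which the phenoxyl radical is trapped at the free para position by a second nitrosodisulfonate radical and loss of imidodisulfonate leaves the p-quinone.

Step 2
Reactants: 2 2,3-dimethoxy-1,4-benzoquinone
Product: 3 2,3-dimethoxybenzene-1,4-diol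
Conditions: Na2S2O4, Et2O/H2O, rt; crude product used at once
Reagents that add atoms: none
Why: dithionite reduction of a benzoquinone to its hydroquinone is fast and clean in a two-phase system.

Step 3
Reactants: 3 2,3-dimethoxybenzene-1,4-diol
Product: 4 1,4-bis(benzyloxy)-2,3-dimethoxybenzene
Conditions: BnBr (2.4 equiv), K2CO3, DMF (degassed), N2, 60 °C
Reagents that add atoms: benzyl bromide, BrCc1ccccc1
Why: Williamson etherification of both phenoxides, with air excluded so that the hydroquinone is not re-oxidised.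

Step 4
Reactants: 4 1,4-bis(benzyloxy)-2,3-dimethoxybenzene
Product: 5 1,4-bis(benzyloxy)-5-bromo-2,3-dimethoxybenzene
Conditions: NBS (1.0 equiv), MeCN, 0 °C to rt
Reagents that add atoms: N-bromosuccinimide, O=C1CCC(=O)N1Br
Why: electrophilic aromatic bromination in which the two free positions are equivalent (each ortho to a benzyloxy and para to a methoxy group) and the first bromine slows a second substitution.

Step 5
Reactants: 5 1,4-bis(benzyloxy)-5-bromo-2,3-dimethoxybenzene; 6 diethyl malonate
Product: 7 diethyl 2-[2,5-bis(benzyloxy)-3,4-dimethoxyphenyl]malonate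
Conditions: Pd(dba)2 (2 mol %), P(t-Bu)3 (4 mol %), K3PO4, toluene, 70 °C
Reagents that add atoms: none
Why: palladium-catalysed α-arylation of a malonate enolate, where the bulky electron-rich phosphine permits oxidative addition into the electron-rich ortho-substituted bromide and the acidic product rests as its enolate, which blocks a second arylation.

Step 6
Reactants: 7 diethyl 2-[2,5-bis(benzyloxy)-3,4-dimethoxyphenyl]malonate
Product: 9 [2,5-bis(benzyloxy)-3,4-dimethoxyphenyl]acetic acid, via arylmalonic acid 8 (not isolated)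
Conditions: KOH, EtOH/H2O, reflux; then aq. HCl (pH 1), dioxane, 90 °C
Reagents that add atoms: potassium hydroxide, [K+].[OH-]
Why: saponification followed by thermal decarboxylation of the arylmalonic acid, conditions under which aryl benzyl ethers are stable.

Step 7
Reactants: 9 [2,5-bis(benzyloxy)-3,4-dimethoxyphenyl]acetic acid; 10 (S)-4-benzyl-1,3-oxazolidin-2-one
Product: 12 (S)-4-benzyl-3-{[2,5-bis(benzyloxy)-3,4-dimethoxyphenyl]acetyl}-1,3-oxazolidin-2-one, via mixed pivalic anhydride 11 (not isolated)
Conditions: PivCl, Et3N, THF, −20 °C; then 10, LiCl, −20 °C to rt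
Reagents that add atoms: none
Why: mixed-anhydride N-acylation of the oxazolidinone under LiCl/Et3N activation, which needs no strong base and attacks the less hindered arylacetyl carbonyl of the anhydride.

Step 8
Reactants: 12 (S)-4-benzyl-3-{[2,5-bis(benzyloxy)-3,4-dimethoxyphenyl]acetyl}-1,3-oxazolidin-2-one; 13 3-bromoprop-1-yne (propargyl bromide)
Product: 15 (S)-4-benzyl-3-{(2S)-2-[2,5-bis(benzyloxy)-3,4-dimethoxyphenyl]pent-4-ynoyl}-1,3-oxazolidin-2-one, via sodium Z-enolate 14 (not isolated)
Conditions: NaHMDS (1.1 equiv), THF, −78 °C; then 13 (3 equiv), −78 to −45 °C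
Reagents that add atoms: none
Why: Evans asymmetric alkylation, in which the chelated Z-enolate is attacked by propargyl bromide on the face opposite the C4 benzyl group of the auxiliary, setting the future C3 as S, while low temperature suppresses ketene loss.

Step 9
Reactants: 15 (S)-4-benzyl-3-{(2S)-2-[2,5-bis(benzyloxy)-3,4-dimethoxyphenyl]pent-4-ynoyl}-1,3-oxazolidin-2-one
Product: 16 (2S)-2-[2,5-bis(benzyloxy)-3,4-dimethoxyphenyl]pent-4-yn-1-ol
Conditions: LiBH4, MeOH (1 equiv), Et2O, 0 °C
Reagents that add atoms: none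
Why: reductive cleavage of the N-acyloxazolidinone by borohydride at the exocyclic carbonyl, where the transient aldehyde is reduced faster than it can enolise and the alkyne and benzyl ethers are inert.

Step 10
Reactants: 17 1,1,2-trimethoxyethane
Product: 18 (Z)-1,2-dimethoxyethene
Conditions: TMSOTf, i-Pr2NEt, CH2Cl2, −20 °C to rt; fractional distillation
Reagents that add atoms: none
Why: acetal-to-enol-ether elimination through a silyl-activated oxocarbenium ion that the hindered amine deprotonates at the only β-carbon, the cis-dialkoxyalkene being the favoured geometry.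

Step 11
Reactants: 18 (Z)-1,2-dimethoxyethene; 19 chromium hexacarbonyl
Product: 22 tetramethylammonium pentacarbonyl[(Z)-2,3-dimethoxyacryloyl]chromate, via (Z)-1,2-dimethoxyvinyllithium 20 (not isolated), via lithium acylchromate 21 (not isolated)
Conditions: t-BuLi, THF, −78 to −20 °C; Cr(CO)6, Et2O/THF, −78 °C to rt; then Me4NBr, degassed H2O, rt
Reagents that add atoms: tetramethylammonium bromide, C[N+](C)(C)C.[Br-]
Why: α-lithiation of an enol ether (same lithium/β-oxygen relationship as in lithiated 5,6-dihydro-1,4-dioxin), addition of the vinyllithium to a carbonyl ligand as in the Fischer carbene synthesis, and cation exchange to the storable ammonium acylmetalate.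

Step 12
Reactants: 22 tetramethylammonium pentacarbonyl[(Z)-2,3-dimethoxyacryloyl]chromate; 16 (2S)-2-[2,5-bis(benzyloxy)-3,4-dimethoxyphenyl]pent-4-yn-1-ol
Product: 24 pentacarbonyl{[(2S)-2-(2,5-bis(benzyloxy)-3,4-dimethoxyphenyl)pent-4-ynyloxy][(Z)-1,2-dimethoxyvinyl]carbene}chromium, via acetoxycarbene complex 23 (not isolated)
Conditions: AcBr (1.0 equiv), CH2Cl2, −40 °C; then 16, −40 to 0 °C
Reagents that add atoms: none
Why: O-acylation of the acylmetalate gives a highly electrophilic acyloxycarbene that undergoes addition–elimination with the primary alcohol (alkoxy exchange at the carbene carbon), attaching the chiral tether under neutral cold conditions that leave C3 untouched.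

Step 13
Reactants: 24 pentacarbonyl{[(2S)-2-(2,5-bis(benzyloxy)-3,4-dimethoxyphenyl)pent-4-ynyloxy][(Z)-1,2-dimethoxyvinyl]carbene}chromium
Product: 26 (3S)-3-[2,5-bis(benzyloxy)-3,4-dimethoxyphenyl]-7,8-dimethoxychroman-6-ol, via tricarbonylchromium arene complex 25 (not isolated)
Conditions: THF (0.005 M), Ar, 55 °C; then air, MeCN, rt
Reagents that add atoms: none
Why: Thermal loss of one CO ligand lets the tethered terminal alkyne coordinate and insert into the Cr=C bond, which forms C8a–C4a and closes the pyran in a 6-exo-dig sense; CO then inserts at the new carbene carbon C5 to give a chromium-bound dienylketene (C5–C6), and 6π-electrocyclisation onto the vinyl β-carbon (C6–C7) followed by tautomerisation closes ring A as the phenol. The closest known reaction type is the intramolecular Dötz benzannulation of alkoxycarbenes whose alkyne is tethered through the carbene oxygen. No stereocentre is created, and C3 is a spectator that cannot epimerise under these neutral conditions. The step needs the regiochemistry opposite to the intermolecular preference (substituted alkyne carbon bound to the carbene carbon), and the O1–C2–C3–C4 tether secures it because the other orientation would demand a four-atom meta bridge across the new arene. It also needs cyclisation to outrun oligomerisation and CO insertion to outrun furan or cyclopentannulation pathways, which high dilution, THF as coordinating solvent and the alkenyl (rather than aryl) carbene should favour. Demetalation is done with air because ceric oxidants would attack the new hydroquinone monoether.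

Step 14
Reactants: 26 (3S)-3-[2,5-bis(benzyloxy)-3,4-dimethoxyphenyl]-7,8-dimethoxychroman-6-ol
Product: 28 5-[(3S)-6-hydroxy-7,8-dimethoxychroman-3-yl]-2,3-dimethoxy-1,4-benzoquinone (CNP0302517.1), via hydroquinone 27 (not isolated)
Conditions: H2 (1 atm), 10% Pd/C, EtOAc, rt; filter under Ar; then Ag2O (1.2 equiv), MgSO4, rt
Reagents that add atoms: none
Why: hydrogenolysis of the two aryl benzyl ethers followed by silver(I) oxide oxidation of the freed ring B hydroquinone, which as a free 1,4-diol should be oxidised far faster than the ring A monoether phenol.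

**Compound list**

1 | 2,3-dimethoxyphenol | COc1cccc(O)c1OC | starting material
2 | 2,3-dimethoxy-1,4-benzoquinone | COC1=C(OC)C(=O)C=CC1=O | intermediate
3 | 2,3-dimethoxybenzene-1,4-diol | COc1c(O)ccc(O)c1OC | intermediate
4 | 1,4-bis(benzyloxy)-2,3-dimethoxybenzene | COc1c(OC)c(OCc2ccccc2)ccc1OCc1ccccc1 | intermediate
5 | 1,4-bis(benzyloxy)-5-bromo-2,3-dimethoxybenzene | COc1c(OC)c(OCc2ccccc2)c(Br)cc1OCc1ccccc1 | intermediate
6 | diethyl malonate | CCOC(=O)CC(=O)OCC | starting material
7 | diethyl 2-[2,5-bis(benzyloxy)-3,4-dimethoxyphenyl]malonate | COc1c(OC)c(OCc2ccccc2)c(C(C(=O)OCC)C(=O)OCC)cc1OCc1ccccc1 | intermediate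
8 | 2-[2,5-bis(benzyloxy)-3,4-dimethoxyphenyl]malonic acid | COc1c(OC)c(OCc2ccccc2)c(C(C(=O)O)C(=O)O)cc1OCc1ccccc1 | intermediate (not isolated)
9 | [2,5-bis(benzyloxy)-3,4-dimethoxyphenyl]acetic acid | COc1c(OC)c(OCc2ccccc2)c(CC(=O)O)cc1OCc1ccccc1 | intermediate
10 | (S)-4-benzyl-1,3-oxazolidin-2-one | O=C1N[C@@H](Cc2ccccc2)CO1 | starting material
11 | pivalic [2,5-bis(benzyloxy)-3,4-dimethoxyphenyl]acetic anhydride | COc1c(OC)c(OCc2ccccc2)c(CC(=O)OC(=O)C(C)(C)C)cc1OCc1ccccc1 | intermediate (not isolated)
12 | (S)-4-benzyl-3-{[2,5-bis(benzyloxy)-3,4-dimethoxyphenyl]acetyl}-1,3-oxazolidin-2-one | COc1c(OC)c(OCc2ccccc2)c(CC(=O)N2C(=O)OC[C@@H]2Cc2ccccc2)cc1OCc1ccccc1 | intermediate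
13 | 3-bromoprop-1-yne (propargyl bromide) | C#CCBr | starting material
14 | sodium (Z)-enolate of 12 | COc1c(OC)c(OCc2ccccc2)c(/C=C(\[O-])N2C(=O)OC[C@@H]2Cc2ccccc2)cc1OCc1ccccc1.[Na+] | intermediate (not isolated)
15 | (S)-4-benzyl-3-{(2S)-2-[2,5-bis(benzyloxy)-3,4-dimethoxyphenyl]pent-4-ynoyl}-1,3-oxazolidin-2-one | COc1c(OC)c(OCc2ccccc2)c([C@H](CC#C)C(=O)N2C(=O)OC[C@@H]2Cc2ccccc2)cc1OCc1ccccc1 | intermediate
16 | (2S)-2-[2,5-bis(benzyloxy)-3,4-dimethoxyphenyl]pent-4-yn-1-ol | COc1c(OC)c(OCc2ccccc2)c([C@H](CC#C)CO)cc1OCc1ccccc1 | intermediate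
17 | 1,1,2-trimethoxyethane | COCC(OC)OC | starting material
18 | (Z)-1,2-dimethoxyethene | CO/C=C\OC | intermediate
19 | chromium hexacarbonyl | O=C=[Cr](=C=O)(=C=O)(=C=O)(=C=O)=C=O | starting material
20 | (Z)-1,2-dimethoxyvinyllithium | [Li]/C(OC)=C/OC | intermediate (not isolated)
21 | lithium pentacarbonyl[(Z)-2,3-dimethoxyacryloyl]chromate | [Li+].[O-]C(=[Cr](=C=O)(=C=O)(=C=O)(=C=O)=C=O)/C(OC)=C/OC | intermediate (not isolated)
22 | tetramethylammonium pentacarbonyl[(Z)-2,3-dimethoxyacryloyl]chromate | C[N+](C)(C)C.[O-]C(=[Cr](=C=O)(=C=O)(=C=O)(=C=O)=C=O)/C(OC)=C/OC | intermediate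
23 | pentacarbonyl{acetoxy[(Z)-1,2-dimethoxyvinyl]carbene}chromium | CC(=O)OC(=[Cr](=C=O)(=C=O)(=C=O)(=C=O)=C=O)/C(OC)=C/OC | intermediate (not isolated)
24 | pentacarbonyl{[(2S)-2-(2,5-bis(benzyloxy)-3,4-dimethoxyphenyl)pent-4-ynyloxy][(Z)-1,2-dimethoxyvinyl]carbene}chromium | COc1c(OC)c(OCc2ccccc2)c([C@H](CC#C)COC(=[Cr](=C=O)(=C=O)(=C=O)(=C=O)=C=O)/C(OC)=C/OC)cc1OCc1ccccc1 | intermediate
25 | tricarbonylchromium η6 complex of 26 on ring A (metal fragment written dot-separated) | COc1c(OC)c(OCc2ccccc2)c([C@H]2COc3c(cc(O)c(OC)c3OC)C2)cc1OCc1ccccc1.O=C=[Cr](=C=O)=C=O | intermediate (not isolated)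
26 | (3S)-3-[2,5-bis(benzyloxy)-3,4-dimethoxyphenyl]-7,8-dimethoxychroman-6-ol | COc1c(OC)c(OCc2ccccc2)c([C@H]2COc3c(cc(O)c(OC)c3OC)C2)cc1OCc1ccccc1 | intermediate
27 | 2-[(3S)-6-hydroxy-7,8-dimethoxychroman-3-yl]-5,6-dimethoxybenzene-1,4-diol | COc1c(OC)c(O)c([C@H]2COc3c(cc(O)c(OC)c3OC)C2)cc1O | intermediate (not isolated)
28 | 5-[(3S)-6-hydroxy-7,8-dimethoxychroman-3-yl]-2,3-dimethoxy-1,4-benzoquinone (CNP0302517.1) | COC1=C(OC)C(=O)C([C@H]2COc3c(cc(O)c(OC)c3OC)C2)=CC1=O | target

**Totals**

Total step count: 14. Longest linear sequence: 12 steps (steps 1–9, 12, 13, 14); steps 10 and 11 form the two-step carbene branch.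

**Steps most likely to fail**

1. Step 13. The vinylcarbene formed after alkyne insertion may close without CO insertion (furan or cyclopentannulation pathways). Intermolecular insertion may also compete and give oligomers, or the electron-rich carbene may decompose before CO loss.
Fallback, setting out from 16 and returning at 26: Appel chlorination of 16 (PPh3, CCl4) should give 1,4-bis(benzyloxy)-5-[(2S)-1-chloropent-4-yn-2-yl]-2,3-dimethoxybenzene F1. Its lithium acetylide (n-BuLi, THF, −78 °C) is added to one carbonyl of dimethyl squarate to give the 4-alkynyl-4-hydroxy-2,3-dimethoxycyclobutenone F2. Thermolysis in toluene at 110 °C (Moore rearrangement: electrocyclic opening to an enynylketene, ring closure, hydrogen transfer) should give the 2,3-dimethoxy-5-alkyl-1,4-benzoquinone F3, in which the squarate supplies C6, C7, C8 and C8a. Dithionite reduction gives the chloroalkyl hydroquinone F4, and Cs2CO3 in degassed DMF closes the pyran by phenoxide displacement of chloride to give 26. Only the hydroxyl ortho to the side chain can reach the chloride, so the C6 hydroxyl stays free.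

2. Step 12. The acetoxycarbene may fragment, or suffer conjugate attack at the β-methoxyvinyl carbon, before the β-branched primary alcohol exchanges at the carbene carbon.
Fallback, setting out from 16 and 22 and returning at 24: 16 is converted at −78 °C (Tf2O, 2,6-di-tert-butylpyridine, CH2Cl2) into (2S)-2-[2,5-bis(benzyloxy)-3,4-dimethoxyphenyl]pent-4-ynyl triflate F5. F5 is used cold and at once to O-alkylate acylmetalate 22 (CH2Cl2, −78 to 0 °C). This is the classical alkylation route to Fischer alkoxycarbenes; it bypasses 23 and gives 24 directly.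

3. Step 11. The vinyllithium may lose lithium methoxide by anti β-elimination to methoxyacetylene, or add only sluggishly to the poorly soluble hexacarbonyl.
Fallback, setting out from 18 and 19 and returning at 22: enol ether 18 is C-acylated with oxalyl chloride at 0 °C to (Z)-3,4-dimethoxy-2-oxobut-3-enoyl chloride F6. On heating, F6 should lose carbon monoxide to give (Z)-2,3-dimethoxyacryloyl chloride F7. Separately, 19 is reduced with potassium graphite in THF at −78 °C to dipotassium pentacarbonylchromate F8. Acylation of F8 by F7 gives potassium pentacarbonyl[(Z)-2,3-dimethoxyacryloyl]chromate F9, and cation exchange with Me4NBr returns to 22. The acyl electrophile/metalate dianion polarity replaces the vinyl nucleophile/metal carbonyl polarity.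

**Further compounds**

F1 | step 13 | 1,4-bis(benzyloxy)-5-[(2S)-1-chloropent-4-yn-2-yl]-2,3-dimethoxybenzene | COc1c(OC)c(OCc2ccccc2)c([C@H](CC#C)CCl)cc1OCc1ccccc1
F2 | step 13 | 4-{(4S)-4-[2,5-bis(benzyloxy)-3,4-dimethoxyphenyl]-5-chloropent-1-ynyl}-4-hydroxy-2,3-dimethoxycyclobut-2-en-1-one (carbinol centre unassigned) | COc1c(OC)c(OCc2ccccc2)c([C@H](CC#CC2(O)C(OC)=C(OC)C2=O)CCl)cc1OCc1ccccc1
F3 | step 13 | 5-{(2S)-2-[2,5-bis(benzyloxy)-3,4-dimethoxyphenyl]-3-chloropropyl}-2,3-dimethoxy-1,4-benzoquinone | COc1c(OC)c(OCc2ccccc2)c([C@H](CC2=CC(=O)C(OC)=C(OC)C2=O)CCl)cc1OCc1ccccc1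
F4 | step 13 | 2-{(2S)-2-[2,5-bis(benzyloxy)-3,4-dimethoxyphenyl]-3-chloropropyl}-5,6-dimethoxybenzene-1,4-diol | COc1c(OC)c(OCc2ccccc2)c([C@H](Cc2cc(O)c(OC)c(OC)c2O)CCl)cc1OCc1ccccc1
F5 | step 12 | (2S)-2-[2,5-bis(benzyloxy)-3,4-dimethoxyphenyl]pent-4-ynyl trifluoromethanesulfonate | COc1c(OC)c(OCc2ccccc2)c([C@H](CC#C)COS(=O)(=O)C(F)(F)F)cc1OCc1ccccc1
F6 | step 11 | (Z)-3,4-dimethoxy-2-oxobut-3-enoyl chloride | ClC(=O)C(=O)/C(OC)=C/OC
F7 | step 11 | (Z)-2,3-dimethoxyacryloyl chloride | ClC(=O)/C(OC)=C/OC
F8 | step 11 | dipotassium pentacarbonylchromate | [K+].[K+].O=C=[Cr-2](=C=O)(=C=O)(=C=O)=C=O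
F9 | step 11 | potassium pentacarbonyl[(Z)-2,3-dimethoxyacryloyl]chromate | [K+].[O-]C(=[Cr](=C=O)(=C=O)(=C=O)(=C=O)=C=O)/C(OC)=C/OC
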